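3.75% is where target sat in the winter run from 2.50 min to 8.00 min: the mean of 5%, 3%, 4% and 3%, good to 0.75 percentage points at a scatter of 1.5 points per reading. So ask what the end must be first, and how fast the flask gets there second.

| flask | substrate | solid partner | remark | time |
|---|---|---|---|---|
| winter | 0.25 mM | 2 equiv | run made earlier |  |
| flask | 0.50 mM | 2.00 equiv |  | 40 min |

- winter (time / min: target / %): 0.667: 20; 1.00: 8; 1.33: 4; 2.50: 5; 3.00: 3; 5.00: 4; 8.00: 3

(readings scatter by 1.5 percentage points)

- the best time, 40 min at the latest, for target
- the amount of target, in percent of the substrate charged, at that time
- the first time at which target reaches 9.8%, in the same percent, in min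

- the numbers in the tables scatter by 1.5 percentage points (one standard deviation)
- at the start none of the solid partner is in solution
- a reading or a percentage of target counts all its forms, free or not

Take the time scales in the order the readings show them. The rise of target goes unread: the winter run opens at 20% at 0.667 min and is already down to 8% at 1.00 min, so its readings show a falling side.

Next comes the fall. Subtract the plateau and read the decay time of the excess:

τ = (t₂ − t₁) / ln[(y₁ − plateau) / (y₂ − plateau)] = 0.248 min

Then comes the plateau. In the winter run it lasts 22.2 decay times without a trend, and the 40 min allowed in the asked flask is far longer than τ, at 161 of them. I read the winter level as a balance, thermodynamic control after a kinetic peak. So carry the plateau ratio, target over everything else the substrate became: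

r = plateau / (1 − plateau) = 0.0390

My own reckoning, assuming that ratio does not depend on concentration: the asked flask ends near 3.75%, with its best before 1.00 min.

The forecast puts the best at 35% at 0.2 min, with 9.8% passed at 0.05 min, and says: “Nothing suggests a later rise”.

The flask gives 19.5% at 0.596 min and reaches 9.8% at 0.148 min.

    substrate → open intermediate (k = 0.0950 s⁻¹)
    solid partner ⇌ fresh partner, rate k2*(cs2 - [fresh partner]) while solid is left; crystals form when [fresh partner] > cs2 (solubility = 0.230 mM, k = 1.70 s⁻¹)
    fresh partner → second intermediate (k = 0.0470 s⁻¹)
    target ⇌ isomer of the product (K = 31.0, k = 0.0980 s⁻¹)
    2 second intermediate → homo product (k = 2300 M⁻¹ s⁻¹)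
    open intermediate + second intermediate → target (k = 3600 M⁻¹ s⁻¹)
    crystals ⇌ target, rate k7*(cs7 - [target]) while solid is left; crystals form when [target] > cs7 (solubility = 0.270 mM, k = 14.0 s⁻¹)

By 40.0 min nearly all of the substrate charged in the flask is isomer of the product, at 96.9%, so r reads as target over isomer, and the forward rate to the isomer, the way back not counted, gives dissolved target a half-life of 0.12 min, short against 40 min. Now take the neighbour with 0.500 equiv of solid partner: it ends with 52.2% as open intermediate and 46.3% as isomer of the product. Applying r to that isomer gives 1.80% of target, and the neighbour holds 1.49%.

Readings and results were generated by integration with constants of no real substance; noise was put on by code.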